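## Structural features

The target is a daucane-type sesquiterpenoid ester: a cyclopentane (ring A, C1–C5) fused through the C1–C5 bond to a cycloheptene (ring B, C1 and C5–C10). C1 is the quaternary carbon with the angular methyl, C4 the tertiary carbinol with the isopropyl group, C5 the ring-fusion CH, C6 the CH bearing the 4-hydroxybenzoate, and C8 the alkene carbon (C8=C9) bearing formyl carbon C14. The four stereocentres C1 (R), C4 (R), C5 (S) and C6 (S) are contiguous. If the face of ring A carrying the C1 methyl is called β, the C4 hydroxyl and the C5–C6 bond are also β, while H5, the isopropyl group and C10 are α, so the ring fusion is trans. With C4 written as a carbonyl, the C4–C5–C6 array is a β-hydroxy ketone with the anti relationship between C5 and C6. The fragile groups are the enal, the tertiary C4 alcohol (loss of water under acid), the aryl ester and the free phenol; two aldehyde-level carbons, C9 and C14, must also be kept away from organometallic reagents. The real difficulty is the absolute configuration of the all-carbon quaternary C1 set among three further stereocentres, together with a seven-membered ring closure that must put the formyl group on C8 and not on C10. The key step uses the fact that ring A with a C4 ketone is a 2,3,3-trisubstituted cyclopentanone: the C1 methyl and the C6 carbinol at C5 are the β- and α-substituents that a conjugate addition–aldol sequence places on a 3-substituted cyclopent-2-enone. C10/C9 and C7/C8/C14 ride along as two acetal-terminated arms that later become ring B.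

## Logic of the disconnections

**20 ⇒ 19.** The C8=C9 bond is cut by an aldol-condensation transform. The enal is the retron, and C14 as an aldehyde makes C8 the natural nucleophile towards a C9 aldehyde. This opens ring B and leaves a monocyclic compound with all four stereocentres and no new one to set. The forward step must close a seven-membered ring with C8 as donor and C9 as acceptor (not C10 onto C14), under conditions that leave the ester, the phenol and the tertiary alcohol alone.

**19 ⇒ 18.** The C9 and C14 aldehydes and the phenol are masked as two dimethyl acetals and an oxan-2-yl ether; no skeletal bond is cut. The reason is that free aldehydes and a free phenol cannot pass through the organometallic, silylation and acylation steps. The gain is a robust, non-enolisable intermediate. The demand is one mild acidic hydrolysis that removes three acetal-type groups and spares the tertiary alcohol and the ester.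

**18 ⇒ 14 + 17, and 17 ⇒ 15.** The acyl C–O bond at C6 is cut, which takes off the aromatic unit as a separately prepared acid and makes the route convergent. The forward acylation must select the hindered secondary C6–OH over the tertiary C4–OH and must not use acid, because the acetals and the phenol ether are acid-labile. Cutting the two O–C bonds to the oxane rings takes 17 back to 15.

**14 ⇒ 13 ⇒ 11 + 12, and 11 ⇒ 10.** The C4–isopropyl bond is cut, since a tertiary carbinol maps onto a ketone plus an isopropyl nucleophile and the C4 ketone is exactly the carbonyl of the aldol pattern. This removes the C4 stereocentre and reveals the β-silyloxy ketone. The forward addition must succeed on a hindered, enolisable cyclopentanone and come from the α face, anti to the C5–C6 bond and the C1 methyl. It also requires the C6 hydroxyl to be masked during the addition and unmasked afterwards (silyl ether of 10).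

**10 ⇒ 6 + 7 + 8.** The C1–CH3 and C5–C6 bonds are cut together. This is the central simplification: three stereocentres (C1, C5, C6) and two skeletal bonds go back to an achiral enone, a methyl donor and an achiral aldehyde. The forward step needs enantiofacial control of methyl delivery to C1, aldol attack on the enolate face that carries the new methyl group, and anti simple diastereoselection. It must also tolerate two acetals in the presence of an aluminium Lewis acid.

**6 ⇒ 4 ⇒ 1 + 2.** The C9 acetal is traced to an aldehyde and this to the terminal alkene of an allyl group (oxidative cleavage of C9=CH2). The bond between C10 and the ring is then cut as a 1,2-addition of an allyl nucleophile to a vinylogous ester with carbonyl transposition. This reduces the enone to two bulk chemicals. The demand is that ozone cleaves the isolated alkene and not the conjugated one, and that the sensitive aldehyde is acetalised without isolation.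

## Other disconnections considered

**Alternative 1:** The cut is the C1–C10 bond of ring B, with the C6–O bond re-formed in the retrosynthetic direction. This leads from the bicyclic enone ketal A2 back to the 2-methylideneoxolane A1, whose ring carbinol carbon is C6 and whose cyclopentene C5=C1 is tetrasubstituted. In the forward sense, heating A1 would cause an aliphatic Claisen rearrangement over C10=C9–O–C6–C5=C1. The five-membered ether would expand into the carbocyclic seven-membered ring with a C9 ketone and a C5=C6 alkene, and the C6 configuration would be relayed suprafacially to quaternary C1.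

- In favour: the step needs no reagent and is stereospecific. The enantiomeric purity of C1 would rest on a secondary carbinol that asymmetric ketone reduction supplies readily; on this point the alternative is the equal or the better of the chosen plan.
- In favour: ring B would emerge with C9 (ketone) and C5=C6 (alkene) chemically distinct, so the position of the later formyl group is not in doubt (enol triflate towards C8, away from neopentyl C10, then formylating carbonylation). Here the alternative is better than the chosen plan, which relies on a steric bias between two aldehydes.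
- In favour: syn hydroboration of C5=C6 from the face opposite the angular methyl would give H5 and the C6 oxygen in the target relationship.
- Against: A1 is an exocyclic enol ether that can slip to the endocyclic isomer. Bond formation at a fully substituted alkene carbon through a ring-constrained, boat-like transition state calls for high temperature.
- Against: A2 carries only C1. C4, C5 and C6 remain to be set, two ketone levels (C4 ketal, C9) have to be addressed in the right order, and C14 is still missing.

In comparison, this key step builds one ring and one stereocentre, where the chosen step builds no ring but three stereocentres. It is concerted where the chosen step is catalyst- and substrate-controlled. In step count it would be clearly longer: roughly six steps to A1 and about ten after A2.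

**Alternative 2:** The cuts are C1–C5 and C7–C8. They take the trans-fused bicyclic C6 ketone A4 back to the acyclic chloromethyl ketone A3, which carries the finished C4 carbinol (as silyl ether) in a three-atom tether to a 1,1-disubstituted diene terminus (C1). In the forward sense, NEt3 in CF3CH2OH would ionise A3 to the C5–C6–C7 oxyallyl cation, which would add across C1 and C8 of the diene in an intramolecular (4+3) cycloaddition.

- In favour: both rings and the C1/C5 ring fusion would arise in one step from an open chain. In skeletal-bond and ring economy this is better than the chosen key step.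
- In favour: C4 already carries its isopropyl group, so the late organometallic addition to a hindered ketone disappears; this too is a point on which the alternative is better.
- Against: the absolute configuration would hang entirely on an acyclic tertiary carbinol flanked by two similar CH2 chains, which is hard to prepare in enantiopure form.
- Against: face selection by this centre and the cis/trans outcome of the ring fusion are not secured by any clear control element for three-atom tethers.
- Against: the diene terminus that must become quaternary C1 carries an inward methyl group, which disfavours the s-cis conformer and the bond formation. The weakly stabilised oxyallyl cation invites solvent capture and Favorskii-type rearrangement.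
- Against: after A4, the C6 ketone must be reduced to the correct epimer, and the C9=C10 alkene moved into conjugation after oxidation of C14.

In comparison, the alternative is structurally the most convergent of all, but it is mechanistically stepwise-cationic with open stereochemical questions, whereas each stereocentre of the chosen plan has a defined source. The step count is similar or somewhat higher, because A3 needs a long linear preparation.

**Alternative 3:** The cut is C4–C5 of ring A. It takes the cyclopentane ester A6 back to the acyclic α-diazo ester A5, in which C1 (methyl, allyl) and the C4 silyloxy methine are already stereodefined. In the forward sense, Rh2(OAc)4 would convert A5 into a rhodium carbenoid at C5, which would insert into the C4–H bond with retention and close the five-membered ring.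

- In favour: the C–H bond is tertiary and oxygen-activated, and 1,5-insertion is the preferred ring size.
- In favour: the β-carbon (C1) has no hydrogen, so hydride shift to an alkene is excluded.
- In favour: C4 is set with certainty from a secondary carbinol and not by face selection on a ketone; on this point the alternative is better than the chosen plan.
- In favour: the allyl and ester arms are different functional groups, so the ring-B termini are differentiated from the start (equal or better). The ester-bearing C5 can be equilibrated to the isomer with the ester on the face of the smaller groups, which is the one required.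
- Against: A5 needs two remote stereocentres in an open chain, one of them an acyclic all-carbon quaternary centre, and a diazo transfer next to that quaternary carbon.
- Against: an alkyl-substituted acceptor carbenoid is not very selective, so insertion into the isopropyl methine or allylic positions and reaction with the alkene are open side channels.
- Against: A6 still lacks C7, C8 and C14, and the C6 stereocentre has to be created afterwards by a separate addition to a C6 aldehyde.

In comparison, the alternative's key step forms one ring and one bond and sets C5 only. Its mechanism is a concerted insertion with reliable retention, but the route around it would be longer (about eight steps to A5 and eight after A6), and C6 would no longer be set together with C1 and C5.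

Key step: step 3

Assumption: 4,4-dimethoxybutanal (8) is taken as a purchasable liquid and distilled before use; compounds carrying the oxan-2-yl group (16, 17, 18) are mixtures of epimers at the oxane acetal carbon, which is removed in step 9.

## Route

Step 1
Reactants: 1 3-ethoxycyclopent-2-en-1-one; 2 allylmagnesium bromide
Product: 4 3-(prop-2-en-1-yl)cyclopent-2-en-1-one, via bromomagnesium alkoxide adduct 3 (not isolated)
Conditions: 2 (1.3 equiv), THF, 0 °C; then 1 M HCl, 0 °C → rt, 30 min
Reagents that add atoms: water, O
Why: The Grignard reagent adds 1,2 to the vinylogous ester; dilute acid then ionises the tertiary allylic alkoxide adduct and hydrolyses the enol ether, moving the carbonyl to the former ethoxy carbon (Stork–Danheiser alkylative carbonyl transposition). The short, cold acid treatment should leave the allyl double bond out of conjugation.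

Step 2
Reactants: 4 3-(prop-2-en-1-yl)cyclopent-2-en-1-one
Product: 6 3-(2,2-dimethoxyethyl)cyclopent-2-en-1-one, via 2-(3-oxocyclopent-1-en-1-yl)acetaldehyde 5 (not isolated)
Conditions: O3, CH2Cl2/MeOH 5:1, Sudan Red 7B, −78 °C; Me2S, −78 → 0 °C; then HC(OMe)3 (3 equiv), TsOH·H2O (5 mol%), 0 °C → rt; Et3N quench
Reagents that add atoms: trimethyl orthoformate, COC(OC)OC (with methanol, CO, source of the two methoxy groups); ozone, [O-][O+]=O (carbonyl oxygen of 5)
Why: Electrophilic ozone cleaves the isolated monosubstituted alkene much faster than the electron-poor conjugated one, and the dye marks the end point (chemoselective ozonolysis with reductive work-up). The doubly activated aldehyde 5 is not isolated but acetalised at once under acid with orthoformate as water scavenger, the aldehyde reacting far faster than the conjugated ketone.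

Step 3
Reactants: 6 3-(2,2-dimethoxyethyl)cyclopent-2-en-1-one; 7 trimethylaluminium; 8 4,4-dimethoxybutanal
Product: 10 (2S,3R)-3-(2,2-dimethoxyethyl)-2-[(1S)-1-hydroxy-4,4-dimethoxybutyl]-3-methylcyclopentan-1-one, via dimethylaluminium enolate 9 (not isolated)
Conditions: Cu(OTf)2 (3 mol%), chiral phosphoramidite L* (BINOL-derived N,N-bis(1-phenylethyl)phosphoramidite, 6 mol%, antipode chosen for Si-face delivery), 7 (1.2 equiv), Et2O, −30 °C; then 8 (2 equiv), −78 → −40 °C; aq. potassium sodium tartrate
Reagents that add atoms: none
Why: AlMe3 reduces Cu(OTf)2 to a monovalent copper–phosphoramidite complex and passes a methyl group to it; π-complexation of the aluminium-activated enone, formation of a trivalent copper σ-intermediate at C1 and reductive elimination deliver methyl to the Si face of the β-carbon and leave the dimethylaluminium enolate 9 (copper-catalysed enantioselective conjugate addition of a trialkylaluminium to a β-substituted cyclic enone, a known route to quaternary centres). Enolate 9, necessarily the E(O)-enolate of a five-membered ring, then adds to 8 through a closed six-membered Zimmerman–Traxler chair with aluminium bridging both oxygens and the aldehyde chain equatorial (three-component conjugate addition–aldol, known for zinc and aluminium enolates of cyclopentenones). No ring is closed: ring A is carried by 6, and the two new bonds are C1–CH3 and C5–C6. C1 (R) is set by the ligand (catalyst control). C5 (S) is set by approach of 8 to the enolate face that carries the new methyl group, anti to the larger, β-branched CH2CH(OMe)2 arm on the adjacent quaternary carbon (substrate control). C6 (S) is set by the chair transition state of the cyclic E-enolate, which gives the anti aldol. The step therefore needs enantiofacial selectivity at C1, diastereofacial selectivity at C5, anti simple selectivity at C5/C6, and chemoselectivity of AlMe3 for conjugate addition over the acetals and over direct methylation of 8. These are served by the ligand, by the size difference between methyl and the acetal arm, by the fixed enolate geometry, and by working in Et2O at low temperature with only a small excess of AlMe3 before 8 is added.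

Step 4
Reactants: 10 (2S,3R)-3-(2,2-dimethoxyethyl)-2-[(1S)-1-hydroxy-4,4-dimethoxybutyl]-3-methylcyclopentan-1-one
Product: 11 (2S,3R)-3-(2,2-dimethoxyethyl)-2-[(1S)-4,4-dimethoxy-1-[(triethylsilyl)oxy]butyl]-3-methylcyclopentan-1-one
Conditions: TESCl (1.5 equiv), imidazole (3 equiv), DMAP (cat.), DMF, 0 °C → rt
Reagents that add atoms: chlorotriethylsilane, CC[Si](Cl)(CC)CC
Why: Silylation of a secondary alcohol with a silyl chloride and imidazole; the chloride is chosen over a silyl triflate because triflates attack dimethyl acetals. The mild base should not reverse the aldol, and the C5 configuration is also the thermodynamically preferred one (side chain trans to the larger C1 arm).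

Step 5
Reactants: 11 (2S,3R)-3-(2,2-dimethoxyethyl)-2-[(1S)-4,4-dimethoxy-1-[(triethylsilyl)oxy]butyl]-3-methylcyclopentan-1-one; 12 isopropylmagnesium chloride
Product: 13 (1R,2S,3R)-3-(2,2-dimethoxyethyl)-2-[(1S)-4,4-dimethoxy-1-[(triethylsilyl)oxy]butyl]-3-methyl-1-(propan-2-yl)cyclopentan-1-ol
Conditions: anhydrous CeCl3 (3 equiv), THF, rt; 12 (3 equiv), −78 °C, 1 h; then 11, −78 → −20 °C; aq. NH4Cl
Reagents that add atoms: none
Why: The organocerium reagent formed in the flask is strongly nucleophilic but weakly basic, so 1,2-addition to the hindered, enolisable ketone should win over enolisation and β-hydride reduction (organocerium carbonyl addition). C4 is set by attack on the α face, anti to the bulky silyloxyalkyl substituent on the adjacent C5 and to the C1 methyl, which places the new hydroxyl cis to the C5–C6 bond.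

Step 6
Reactants: 13 (1R,2S,3R)-3-(2,2-dimethoxyethyl)-2-[(1S)-4,4-dimethoxy-1-[(triethylsilyl)oxy]butyl]-3-methyl-1-(propan-2-yl)cyclopentan-1-ol
Product: 14 (1R,2S,3R)-3-(2,2-dimethoxyethyl)-2-[(1S)-1-hydroxy-4,4-dimethoxybutyl]-3-methyl-1-(propan-2-yl)cyclopentan-1-ol
Conditions: TBAF (1.5 equiv), THF, 0 °C → rt; chromatography on Et3N-buffered silica
Reagents that add atoms: none
Why: Fluoride cleaves the triethylsilyl ether and leaves the acetals and the tertiary alcohol untouched (fluoride-mediated desilylation). Buffered silica prevents the γ-hydroxy acetal from closing to a cyclic mixed acetal.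

Step 7
Reactants: 15 4-hydroxybenzoic acid
Product: 17 4-(oxan-2-yloxy)benzoic acid, via bis(oxan-2-yl) derivative 16 (not isolated)
Conditions: 3,4-dihydro-2H-pyran (3 equiv), PPTS (5 mol%), CH2Cl2, rt; evaporate; 2 M NaOH, THF/MeOH, rt; AcOH to pH 5–6, 0 °C
Reagents that add atoms: 3,4-dihydro-2H-pyran, C1=COCCC1
Why: Acid-catalysed addition of phenol and acid to the enol ether gives the bis-tetrahydropyranyl compound, whose acetal ester is saponified selectively while the aryl acetal ether is stable to base (tetrahydropyranyl protection, ester hydrolysis).

Step 8
Reactants: 14 (1R,2S,3R)-3-(2,2-dimethoxyethyl)-2-[(1S)-1-hydroxy-4,4-dimethoxybutyl]-3-methyl-1-(propan-2-yl)cyclopentan-1-ol; 17 4-(oxan-2-yloxy)benzoic acid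
Product: 18 (1S)-1-[(1S,2R,5R)-5-(2,2-dimethoxyethyl)-2-hydroxy-5-methyl-2-(propan-2-yl)cyclopentyl]-4,4-dimethoxybutyl 4-(oxan-2-yloxy)benzoate
Conditions: 17 (2 equiv), EDC·HCl (2.5 equiv), DMAP (2 equiv), CH2Cl2, rt → 35 °C
Reagents that add atoms: none
Why: Carbodiimide activation with DMAP as acyl-transfer agent (Steglich esterification) is base-buffered and therefore compatible with the acetals and the phenol ether. The secondary C6–OH is acylated in preference to the far more hindered tertiary C4–OH, with retention at C6.

Step 9
Reactants: 18 (1S)-1-[(1S,2R,5R)-5-(2,2-dimethoxyethyl)-2-hydroxy-5-methyl-2-(propan-2-yl)cyclopentyl]-4,4-dimethoxybutyl 4-(oxan-2-yloxy)benzoate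
Product: 19 (1S)-1-[(1S,2R,5R)-2-hydroxy-5-methyl-5-(2-oxoethyl)-2-(propan-2-yl)cyclopentyl]-4-oxobutyl 4-hydroxybenzoate
Conditions: PPTS (0.3 equiv), acetone/H2O 9:1, 50 °C; NaHCO3 work-up; used crude
Reagents that add atoms: water, O
Why: Mild acid-catalysed hydrolysis (transacetalisation to acetone) removes both dimethyl acetals and the aryl tetrahydropyranyl ether in one operation. The benzoate and the tertiary alcohol are stable at this acidity, and no stereocentre is enolisable.

Step 10
Reactants: 19 (1S)-1-[(1S,2R,5R)-2-hydroxy-5-methyl-5-(2-oxoethyl)-2-(propan-2-yl)cyclopentyl]-4-oxobutyl 4-hydroxybenzoate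
Product: 20 (3R,3aS,4S,8aR)-6-formyl-3-hydroxy-8a-methyl-3-(propan-2-yl)-1,2,3,3a,4,5,8,8a-octahydroazulen-4-yl 4-hydroxybenzoate (target)
Conditions: Bn2NH·TFA (0.5 equiv), toluene (0.01 M), 50 °C
Reagents that add atoms: none
Why: Secondary-amine catalysis turns the unhindered C14 aldehyde into its enamine (nucleophilic C8), which attacks the C9 iminium in a 7-membered Mannich-type closure; loss of the amine gives the conjugated enal (amine-catalysed intramolecular aldol condensation of a 1,8-dialdehyde). The competing closure from C10 would need a neopentyl enamine carbon and would put the formyl-bearing alkene carbon next to quaternary C1, so it should be disfavoured kinetically and thermodynamically. No stereocentre is formed or touched.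

## Compound list

1 | 3-ethoxycyclopent-2-en-1-one | CCOC1=CC(=O)CC1 | starting material
2 | allylmagnesium bromide | C=CC[Mg]Br | starting material
3 | bromomagnesium 3-ethoxy-1-(prop-2-en-1-yl)cyclopent-2-en-1-olate (racemic) | CCOC1=CC(CC=C)(O[Mg]Br)CC1 | intermediate (not isolated)
4 | 3-(prop-2-en-1-yl)cyclopent-2-en-1-one | C=CCC1=CC(=O)CC1 | intermediate
5 | 2-(3-oxocyclopent-1-en-1-yl)acetaldehyde | O=CCC1=CC(=O)CC1 | intermediate (not isolated)
6 | 3-(2,2-dimethoxyethyl)cyclopent-2-en-1-one | COC(OC)CC1=CC(=O)CC1 | intermediate
7 | trimethylaluminium | C[Al](C)C | starting material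
8 | 4,4-dimethoxybutanal | COC(OC)CCC=O | starting material
9 | dimethylaluminium (3R)-3-(2,2-dimethoxyethyl)-3-methylcyclopent-1-en-1-olate | C[Al](C)OC1=C[C@@](C)(CC(OC)OC)CC1 | intermediate (not isolated)
10 | (2S,3R)-3-(2,2-dimethoxyethyl)-2-[(1S)-1-hydroxy-4,4-dimethoxybutyl]-3-methylcyclopentan-1-one | O=C1CC[C@](C)(CC(OC)OC)[C@H]1[C@@H](O)CCC(OC)OC | intermediate
11 | (2S,3R)-3-(2,2-dimethoxyethyl)-2-[(1S)-4,4-dimethoxy-1-[(triethylsilyl)oxy]butyl]-3-methylcyclopentan-1-one | O=C1CC[C@](C)(CC(OC)OC)[C@H]1[C@@H](O[Si](CC)(CC)CC)CCC(OC)OC | intermediate
12 | isopropylmagnesium chloride | CC(C)[Mg]Cl | starting material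
13 | (1R,2S,3R)-3-(2,2-dimethoxyethyl)-2-[(1S)-4,4-dimethoxy-1-[(triethylsilyl)oxy]butyl]-3-methyl-1-(propan-2-yl)cyclopentan-1-ol | CC(C)[C@]1(O)CC[C@](C)(CC(OC)OC)[C@H]1[C@@H](O[Si](CC)(CC)CC)CCC(OC)OC | intermediate
14 | (1R,2S,3R)-3-(2,2-dimethoxyethyl)-2-[(1S)-1-hydroxy-4,4-dimethoxybutyl]-3-methyl-1-(propan-2-yl)cyclopentan-1-ol | CC(C)[C@]1(O)CC[C@](C)(CC(OC)OC)[C@H]1[C@@H](O)CCC(OC)OC | intermediate
15 | 4-hydroxybenzoic acid | O=C(O)c1ccc(O)cc1 | starting material
16 | oxan-2-yl 4-(oxan-2-yloxy)benzoate (epimers at both oxane C2) | O=C(OC1CCCCO1)c1ccc(OC2CCCCO2)cc1 | intermediate (not isolated)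
17 | 4-(oxan-2-yloxy)benzoic acid (racemic at oxane C2) | O=C(O)c1ccc(OC2CCCCO2)cc1 | intermediate
18 | (1S)-1-[(1S,2R,5R)-5-(2,2-dimethoxyethyl)-2-hydroxy-5-methyl-2-(propan-2-yl)cyclopentyl]-4,4-dimethoxybutyl 4-(oxan-2-yloxy)benzoate (epimers at oxane C2) | CC(C)[C@]1(O)CC[C@](C)(CC(OC)OC)[C@H]1[C@@H](OC(=O)c1ccc(OC2CCCCO2)cc1)CCC(OC)OC | intermediate
19 | (1S)-1-[(1S,2R,5R)-2-hydroxy-5-methyl-5-(2-oxoethyl)-2-(propan-2-yl)cyclopentyl]-4-oxobutyl 4-hydroxybenzoate | CC(C)[C@]1(O)CC[C@](C)(CC=O)[C@H]1[C@@H](OC(=O)c1ccc(O)cc1)CCC=O | intermediate
20 | (3R,3aS,4S,8aR)-6-formyl-3-hydroxy-8a-methyl-3-(propan-2-yl)-1,2,3,3a,4,5,8,8a-octahydroazulen-4-yl 4-hydroxybenzoate | CC(C)[C@]1(O)CC[C@]2(C)CC=C(C=O)C[C@H](OC(=O)c3ccc(O)cc3)[C@H]21 | target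

## Step count and least certain steps

Total: 10 steps. Longest linear sequence: 9 steps (steps 1–6 and 8–10); step 7 is a one-step side branch.

**Step 3 (key step).** The most likely failure is incomplete or unselective aldol capture. Enolate 9 is shielded by the adjacent quaternary carbon and only moderately nucleophilic. Methyl transfer from residual AlMe3 to 8, hydride transfer of the aldol–Tishchenko type within the aluminium aldolate, and reversal of the aldol can therefore compete. Face selection between the methyl group and the acetal arm may also be incomplete. In addition, five-membered enones are less reactive and less selectively differentiated than six-membered ones in the copper step. The fallback separates the two bond formations. It sets out from 6 and 7 under the conditions of step 3, but the enolate 9 is quenched with Me3SiOTf to give trimethyl{[(3R)-3-(2,2-dimethoxyethyl)-3-methylcyclopent-1-en-1-yl]oxy}silane F1, which is isolated. This allows the enantiomeric purity of the quaternary centre to be checked and, if necessary, the conjugate addition alone to be moved to another catalyst class. F1 is then cleaved with MeLi in THF to the lithium enolate, transmetallated with ZnCl2, and treated with 8 at −78 °C. The zinc enolate reacts through the same closed transition state and returns to the route at 10.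

**Step 10.** The most likely failure is ring closure in the wrong sense or not at all. If the enamine on the C9 aldehyde reacts through C10 with the C14 aldehyde, a regioisomeric cycloheptene carbaldehyde results; slow seven-membered closure would also leave room for intermolecular condensation. The fallback makes the C8=C9 bond by ring-closing metathesis, which is regiochemically fixed by construction. It sets out from 4 and ends at 20.

- Compound 4 takes the place of 6 in the conjugate methylation–aldol with 7 and 8 and gives (2S,3R)-2-[(1S)-1-hydroxy-4,4-dimethoxybutyl]-3-methyl-3-(prop-2-en-1-yl)cyclopentan-1-one F2.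
- Silylation as in step 4 gives (2S,3R)-2-[(1S)-4,4-dimethoxy-1-[(triethylsilyl)oxy]butyl]-3-methyl-3-(prop-2-en-1-yl)cyclopentan-1-one F3.
- Addition of the cerium reagent from 12 gives (1R,2S,3R)-2-[(1S)-4,4-dimethoxy-1-[(triethylsilyl)oxy]butyl]-3-methyl-1-(propan-2-yl)-3-(prop-2-en-1-yl)cyclopentan-1-ol F4.
- TBAF gives (1R,2S,3R)-2-[(1S)-1-hydroxy-4,4-dimethoxybutyl]-3-methyl-1-(propan-2-yl)-3-(prop-2-en-1-yl)cyclopentan-1-ol F5.
- Esterification with 17 as in step 8 gives (1S)-1-[(1S,2R,5R)-2-hydroxy-5-methyl-2-(propan-2-yl)-5-(prop-2-en-1-yl)cyclopentyl]-4,4-dimethoxybutyl 4-(oxan-2-yloxy)benzoate F6.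
- Hydrolysis as in step 9 gives (1S)-1-[(1S,2R,5R)-2-hydroxy-5-methyl-2-(propan-2-yl)-5-(prop-2-en-1-yl)cyclopentyl]-4-oxobutyl 4-hydroxybenzoate F7.
- α-Methylenation of the single aldehyde (aqueous formaldehyde, pyrrolidine/propionic acid, i-PrOH, 45 °C) gives (1S)-1-[(1S,2R,5R)-2-hydroxy-5-methyl-2-(propan-2-yl)-5-(prop-2-en-1-yl)cyclopentyl]-3-methylidene-4-oxobutyl 4-hydroxybenzoate F8; the electron-poor phenol is expected to resist aminomethylation.
- Ring-closing metathesis of the allyl group with the 2-substituted acrolein (second-generation Hoveyda–Grubbs catalyst, toluene, 80 °C, high dilution) expels ethene and gives 20.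

**Step 5.** The most likely failure is enolisation or β-hydride reduction of the hindered cyclopentanone in place of addition, or incomplete face selection, because the α face also carries the acetal arm on C1 in a 1,3-relationship to the carbonyl. The fallback sets out from 11 and uses a smaller, sp2-hybridised nucleophile that cannot transfer hydride. Isopropenylmagnesium bromide with CeCl3 in THF at −78 °C gives (1S,2S,3R)-3-(2,2-dimethoxyethyl)-2-[(1S)-4,4-dimethoxy-1-[(triethylsilyl)oxy]butyl]-3-methyl-1-(prop-1-en-2-yl)cyclopentan-1-ol F9. Hydrogenation of the 1,1-disubstituted alkene (H2, PtO2, EtOAc) then returns to the route at 13.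

**Step 2.** The most likely failure is loss of the acetal arm by elimination of methanol into conjugation, or over-oxidation. The intermediate 5 and the product 6 have a CH2 group flanked by the enone and the aldehyde or acetal carbon, and the enol form of 5 is ozone-sensitive. The fallback avoids the free aldehyde altogether and sets out from 1. Addition of (Z)-2-ethoxyvinyllithium (from (Z)-1-bromo-2-ethoxyethene and t-BuLi, THF, −78 °C) and mild acidic transposition give 3-[(Z)-2-ethoxyethenyl]cyclopent-2-en-1-one F10. Acid-catalysed 1,6-addition of methanol with alkoxy exchange (MeOH, HC(OMe)3, PPTS, rt) then returns to the route at 6.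

## Further compounds

F1 | step 3 | trimethyl{[(3R)-3-(2,2-dimethoxyethyl)-3-methylcyclopent-1-en-1-yl]oxy}silane | C[Si](C)(C)OC1=C[C@@](C)(CC(OC)OC)CC1
F2 | step 10 | (2S,3R)-2-[(1S)-1-hydroxy-4,4-dimethoxybutyl]-3-methyl-3-(prop-2-en-1-yl)cyclopentan-1-one | O=C1CC[C@](C)(CC=C)[C@H]1[C@@H](O)CCC(OC)OC
F3 | step 10 | (2S,3R)-2-[(1S)-4,4-dimethoxy-1-[(triethylsilyl)oxy]butyl]-3-methyl-3-(prop-2-en-1-yl)cyclopentan-1-one | O=C1CC[C@](C)(CC=C)[C@H]1[C@@H](O[Si](CC)(CC)CC)CCC(OC)OC
F4 | step 10 | (1R,2S,3R)-2-[(1S)-4,4-dimethoxy-1-[(triethylsilyl)oxy]butyl]-3-methyl-1-(propan-2-yl)-3-(prop-2-en-1-yl)cyclopentan-1-ol | CC(C)[C@]1(O)CC[C@](C)(CC=C)[C@H]1[C@@H](O[Si](CC)(CC)CC)CCC(OC)OC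
F5 | step 10 | (1R,2S,3R)-2-[(1S)-1-hydroxy-4,4-dimethoxybutyl]-3-methyl-1-(propan-2-yl)-3-(prop-2-en-1-yl)cyclopentan-1-ol | CC(C)[C@]1(O)CC[C@](C)(CC=C)[C@H]1[C@@H](O)CCC(OC)OC
F6 | step 10 | (1S)-1-[(1S,2R,5R)-2-hydroxy-5-methyl-2-(propan-2-yl)-5-(prop-2-en-1-yl)cyclopentyl]-4,4-dimethoxybutyl 4-(oxan-2-yloxy)benzoate (epimers at oxane C2) | CC(C)[C@]1(O)CC[C@](C)(CC=C)[C@H]1[C@@H](OC(=O)c1ccc(OC2CCCCO2)cc1)CCC(OC)OC
F7 | step 10 | (1S)-1-[(1S,2R,5R)-2-hydroxy-5-methyl-2-(propan-2-yl)-5-(prop-2-en-1-yl)cyclopentyl]-4-oxobutyl 4-hydroxybenzoate | CC(C)[C@]1(O)CC[C@](C)(CC=C)[C@H]1[C@@H](OC(=O)c1ccc(O)cc1)CCC=O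
F8 | step 10 | (1S)-1-[(1S,2R,5R)-2-hydroxy-5-methyl-2-(propan-2-yl)-5-(prop-2-en-1-yl)cyclopentyl]-3-methylidene-4-oxobutyl 4-hydroxybenzoate | CC(C)[C@]1(O)CC[C@](C)(CC=C)[C@H]1[C@@H](OC(=O)c1ccc(O)cc1)CC(=C)C=O
F9 | step 5 | (1S,2S,3R)-3-(2,2-dimethoxyethyl)-2-[(1S)-4,4-dimethoxy-1-[(triethylsilyl)oxy]butyl]-3-methyl-1-(prop-1-en-2-yl)cyclopentan-1-ol | C=C(C)[C@]1(O)CC[C@](C)(CC(OC)OC)[C@H]1[C@@H](O[Si](CC)(CC)CC)CCC(OC)OC
F10 | step 2 | 3-[(Z)-2-ethoxyethenyl]cyclopent-2-en-1-one | CCO/C=C\C1=CC(=O)CC1
A1 | alternative 1 | 7-methyl-6-[(2S)-5-methylideneoxolan-2-yl]-1,4-dioxaspiro[4.4]non-6-ene (Claisen substrate) | C=C1CC[C@@H](C2=C(C)CCC23OCCO3)O1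
A2 | alternative 1 | (3aR)-3a-methyl-2,3,3a,4,6,7-hexahydroazulene-1,5-dione 1-(ethane-1,2-diyl ketal) (Claisen product; C9 ketone, C5=C6, C4 ketal) | O=C1C[C@@]2(C)CCC3(OCCO3)C2=CCC1
A3 | alternative 2 | (4S,7E,9E)-11-[(tert-butyldimethylsilyl)oxy]-1-chloro-7-methyl-4-(propan-2-yl)-4-[(triethylsilyl)oxy]undeca-7,9-dien-2-one (oxyallyl precursor) | CC(C)[C@@](O[Si](CC)(CC)CC)(CC(=O)CCl)CC/C(C)=C/C=C/CO[Si](C)(C)C(C)(C)C
A4 | alternative 2 | (3R,3aR,8aR)-6-{[(tert-butyldimethylsilyl)oxy]methyl}-8a-methyl-3-(propan-2-yl)-3-[(triethylsilyl)oxy]-2,3,3a,5,6,8a-hexahydroazulen-4(1H)-one (cycloadduct; C6 ketone, C9=C10, either configuration at the silyloxymethyl-bearing carbon) | CC(C)[C@]1(O[Si](CC)(CC)CC)CC[C@]2(C)C=CC(CO[Si](C)(C)C(C)(C)C)CC(=O)[C@H]21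
A5 | alternative 3 | methyl (3R,6R)-6-[(tert-butyldimethylsilyl)oxy]-2-diazo-3,7-dimethyl-3-(prop-2-en-1-yl)octanoate (insertion substrate) | COC(=O)C(=[N+]=[N-])[C@@](C)(CC=C)CC[C@@H](O[Si](C)(C)C(C)(C)C)C(C)C
A6 | alternative 3 | methyl (1R,2R,5R)-2-[(tert-butyldimethylsilyl)oxy]-5-methyl-2-(propan-2-yl)-5-(prop-2-en-1-yl)cyclopentane-1-carboxylate (insertion product) | CC(C)[C@]1(O[Si](C)(C)C(C)(C)C)CC[C@](C)(CC=C)[C@H]1C(=O)OC
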